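**Retrosynthetic overview**

1. Target 22 is taken back through its benzyl ether 21 and naphthol 20 to naphthol ester 18; after the ring construction only ester removal, one O-methylation and debenzylation remain.
2. Key disconnection: the naphthalene ring that carries C1' (bonded to chroman C4) and the C4' methoxy group, peri to the C5' methoxy group, is opened at C1'–C2' and C3'–C4'. This gives 7-methoxyphthalide 14 (its C3 becomes C1', its lactone carbonyl C4', its 7-methoxy group the C5' methoxy) and methyl acrylate 15 (C2', C3').
3. Phthalide 14 comes from the cis aldehyde 10 and ortho-lithiated N,N-diethyl-2-methoxybenzamide 11.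
4. C4 is set by hydrogenation of 2H-chromene-4-carboxylate 8 anti to the C2 methyl group (kinetic cis control; an equilibration at C4 is avoided because the peri benzyloxy group could favour trans). C2 is set by copper hydride conjugate reduction of chromone 4, made from 2',6'-dihydroxyacetophenone 1.
5. Ring order: pyranone ring (step 2), phthalide lactone (step 8), second naphthalene ring (step 9, which consumes the lactone).

Key step: step 9

Remark on locants: chroman atoms are unprimed; naphthalene atoms are primed, with C1' bonded to chroman C4 and the methoxy groups at C4' and C5'. The descriptor at chroman C4 is R in 9, 10, 13, 14, 16 and 17 and S in 18 to 22 only because the CIP priorities of the C4 substituents change; the spatial arrangement (substituent cis to the C2 methyl) is the same throughout.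

Assumption: (R)-DTBM-SEGPHOS is written on the assumption that its copper hydride delivers hydride to the face of the chromone that gives the 2S ketone; if the sense is the opposite, the (S)-ligand is used with no other change.

**Route**

Step 1
Reactants: 1 2',6'-dihydroxyacetophenone
Product: 2 1-[2-(benzyloxy)-6-hydroxyphenyl]ethan-1-one
Conditions: BnBr (1.05 equiv), K2CO3, acetone, reflux
Reagents that add atoms: benzyl bromide, BrCc1ccccc1
Why: Williamson etherification that should stop at the mono-ether, because the remaining phenol is locked in a hydrogen bond to the ketone and is much less nucleophilic.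

Step 2
Reactants: 2 1-[2-(benzyloxy)-6-hydroxyphenyl]ethan-1-one
Product: 4 5-(benzyloxy)-2-methyl-4H-chromen-4-one, via diketone 3 (not isolated)
Conditions: NaH, EtOAc, THF, reflux; then conc. HCl, MeOH, 60 °C
Reagents that add atoms: ethyl acetate, CCOC(C)=O
Why: Claisen condensation of the methyl ketone enolate with ethyl acetate gives the 1,3-diketone, and acid-catalysed cyclodehydration of the phenol onto the enolised diketone closes the pyranone ring of the 2-methylchromone.

Step 3
Reactants: 4 5-(benzyloxy)-2-methyl-4H-chromen-4-one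
Product: 6 (S)-5-(benzyloxy)-2-methylchroman-4-one, via silyl enol ether 5 (not isolated)
Conditions: Cu(OAc)2 (cat.), (R)-DTBM-SEGPHOS (cat.), (EtO)2MeSiH, toluene, 0 °C; then aq. HCl (1 M), THF, 0 °C
Reagents that add atoms: none
Why: Asymmetric copper hydride conjugate reduction in which the bisphosphine-ligated copper hydride adds hydride to one enantiotopic face of C2 and so sets C2 (S), while the enolate is held as the silyl enol ether, which protects the carbonyl from 1,2-reduction until hydrolysis.

Step 4
Reactants: 6 (S)-5-(benzyloxy)-2-methylchroman-4-one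
Product: 7 (S)-5-(benzyloxy)-2-methyl-2H-chromen-4-yl trifluoromethanesulfonate
Conditions: Tf2O, 2,6-di-tert-butyl-4-methylpyridine, CH2Cl2, 0 °C to rt
Reagents that add atoms: trifluoromethanesulfonic anhydride, O=S(=O)(OS(=O)(=O)C(F)(F)F)C(F)(F)F
Why: O-Triflation of the electron-rich aryl ketone followed by loss of a C3 proton gives the enol triflate without a free enolate, so the retro-oxa-Michael ring opening that would racemise C2 is avoided.

Step 5
Reactants: 7 (S)-5-(benzyloxy)-2-methyl-2H-chromen-4-yl trifluoromethanesulfonate
Product: 8 methyl (S)-5-(benzyloxy)-2-methyl-2H-chromene-4-carboxylate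
Conditions: Pd(OAc)2 (cat.), dppp, CO (1 atm), Et3N, MeOH/DMF, 60 °C
Reagents that add atoms: carbon monoxide, [C-]#[O+]; methanol, CO
Why: Palladium-catalysed methoxycarbonylation of an enol triflate (oxidative addition to zerovalent palladium, CO insertion, methanolysis of the acylpalladium), in which the in-plane C2–O bond of the 2H-chromene is not ionised and C2 is untouched.

Step 6
Reactants: 8 methyl (S)-5-(benzyloxy)-2-methyl-2H-chromene-4-carboxylate
Product: 9 methyl (2S,4R)-5-(benzyloxy)-2-methylchroman-4-carboxylate (cis)
Conditions: H2 (3 atm), 10% Pd/C, 2,2'-bipyridyl, EtOAc/MeOH, rt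
Reagents that add atoms: none
Why: Heterogeneous syn hydrogenation should deliver hydrogen to the face of the C3=C4 bond opposite the C2 methyl group, which sets C4 with the ester cis to the methyl group under kinetic control, while the bipyridyl-poisoned catalyst is known to spare phenolic benzyl ethers.

Step 7
Reactants: 9 methyl (2S,4R)-5-(benzyloxy)-2-methylchroman-4-carboxylate
Product: 10 (2S,4R)-5-(benzyloxy)-2-methylchroman-4-carbaldehyde (cis)
Conditions: i-Bu2AlH (1.1 equiv), CH2Cl2, −78 °C; aq. potassium sodium tartrate
Reagents that add atoms: none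
Why: Partial ester reduction stops at the tetrahedral aluminium hemiacetal at −78 °C and releases the aldehyde only on work-up, and the cold, non-basic conditions should keep the epimerisable C4 centre intact, the aldehyde being used at once.

Step 8
Reactants: 10 (2S,4R)-5-(benzyloxy)-2-methylchroman-4-carbaldehyde; 11 N,N-diethyl-2-methoxybenzamide
Product: 14 3-[(2S,4R)-5-(benzyloxy)-2-methylchroman-4-yl]-7-methoxy-2-benzofuran-1(3H)-one (both epimers at the lactone carbon), via aryllithium 12 (not isolated), via hydroxy amide 13 (not isolated)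
Conditions: s-BuLi, TMEDA, THF, −78 °C; add 10, −78 °C; AcOH; then TsOH·H2O (cat.), toluene, 80 °C
Reagents that add atoms: none
Why: Directed ortho-metalation occurs next to the amide (the stronger director) rather than next to the methoxy group, the aryllithium adds 1,2 to the aldehyde faster than it enolises it at −78 °C, and acid-catalysed lactonisation expels diethylamine; the new carbinol centre needs no control because it is deprotonated in step 9.

Step 9
Reactants: 14 3-[(2S,4R)-5-(benzyloxy)-2-methylchroman-4-yl]-7-methoxy-2-benzofuran-1(3H)-one; 15 methyl acrylate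
Product: 18 methyl 4-[(2S,4S)-5-(benzyloxy)-2-methylchroman-4-yl]-1-hydroxy-8-methoxy-2-naphthoate, via lithiated phthalide 16 (not isolated), via hydroxy tetralone 17 (not isolated)
Conditions: LiN(i-Pr)2 (1.2 equiv), THF, −78 °C; methyl acrylate, −78 to 0 °C; AcOH; then TsOH·H2O (cat.), toluene, 50 °C
Reagents that add atoms: none
Why: LiN(i-Pr)2 removes the only acidic proton, the phthalide C3–H (benzylic, next to the lactone oxygen and conjugated through the arene to the carbonyl), while the unactivated chroman C4–H is left alone and keeps its configuration; the delocalised anion 16 then adds 1,4 to methyl acrylate and forms C1'–C2' at a quaternary carbon. The resulting ester enolate attacks the lactone carbonyl in a six-membered Dieckmann closure of the 6-(enolexo)-exo-trig type that forms C3'–C4', and collapse of the tetrahedral intermediate opens the lactone to the tertiary alkoxide of hydroxy tetralone 17. This is the Michael–Dieckmann annulation of 3-substituted phthalide anions with acrylates, the leaving-group-free relative of the Hauser annulation. Acid then ionises the tertiary benzylic alcohol, and loss of a C2' proton from the enolised β-keto ester gives the aromatic 1-naphthol ester directly; this aromatising path is expected to outrun a hydride shift from chroman C4 or elimination toward it, which is the selectivity on which the C4 stereocentre depends. No new stereocentre survives, since the carbinol carbon and the ester-bearing carbon of 17 both become aromatic; the peri relation of the new C4' oxygen to the C5' methoxy group is fixed by the 7-methoxy group of the phthalide, and 1,4- over 1,2-addition follows from the soft, delocalised anion.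

Step 10
Reactants: 18 methyl 4-[(2S,4S)-5-(benzyloxy)-2-methylchroman-4-yl]-1-hydroxy-8-methoxy-2-naphthoate
Product: 19 4-[(2S,4S)-5-(benzyloxy)-2-methylchroman-4-yl]-1-hydroxy-8-methoxy-2-naphthoic acid
Conditions: KOH, EtOH/H2O, reflux, Ar; then aq. HCl
Reagents that add atoms: potassium hydroxide (aqueous), [K+].[OH-]
Why: Saponification of the hydrogen-bonded salicylate-type ester needs hot aqueous hydroxide, which the benzyl ether, the chroman and the non-acidic diarylmethine C4–H should all tolerate.

Step 11
Reactants: 19 4-[(2S,4S)-5-(benzyloxy)-2-methylchroman-4-yl]-1-hydroxy-8-methoxy-2-naphthoic acid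
Product: 20 4-[(2S,4S)-5-(benzyloxy)-2-methylchroman-4-yl]-8-methoxynaphthalen-1-ol
Conditions: Cu2O (cat.), 1,10-phenanthroline, NMP/quinoline, 170 °C, Ar
Reagents that add atoms: none
Why: Copper-mediated protodecarboxylation of an ortho-hydroxy naphthoic acid, which is eased because the ipso-protonated keto tautomer of a 1-naphthol-2-carboxylic acid is a β-keto acid.

Step 12
Reactants: 20 4-[(2S,4S)-5-(benzyloxy)-2-methylchroman-4-yl]-8-methoxynaphthalen-1-ol
Product: 21 (2S,4S)-5-(benzyloxy)-4-(4,5-dimethoxynaphthalen-1-yl)-2-methylchroman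
Conditions: MeI, K2CO3, DMF, 40 °C, Ar
Reagents that add atoms: iodomethane, CI
Why: Williamson O-methylation of the peri naphthol, the only free hydroxyl group in the molecule, completes the 4',5'-dimethoxy pattern.

Step 13
Reactants: 21 (2S,4S)-5-(benzyloxy)-4-(4,5-dimethoxynaphthalen-1-yl)-2-methylchroman
Product: 22 (2S,4S)-4-(4,5-dimethoxynaphthalen-1-yl)-2-methylchroman-5-ol (cladonaphchrom B)
Conditions: H2 (1 atm), 10% Pd/C, EtOAc/MeOH, rt
Reagents that add atoms: none
Why: Hydrogenolysis of the benzyl aryl ether under mild conditions should leave the methyl ethers, the naphthalene and the diarylmethine C4–C1' bond untouched.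

**Compound list**

1 | 2',6'-dihydroxyacetophenone | CC(=O)c1c(O)cccc1O | starting material
2 | 1-[2-(benzyloxy)-6-hydroxyphenyl]ethan-1-one | CC(=O)c1c(O)cccc1OCc1ccccc1 | intermediate
3 | 1-[2-(benzyloxy)-6-hydroxyphenyl]butane-1,3-dione | CC(=O)CC(=O)c1c(O)cccc1OCc1ccccc1 | intermediate
4 | 5-(benzyloxy)-2-methyl-4H-chromen-4-one | CC1=CC(=O)c2c(OCc3ccccc3)cccc2O1 | intermediate
5 | (S)-{[5-(benzyloxy)-2-methyl-2H-chromen-4-yl]oxy}diethoxy(methyl)silane | C[C@H]1C=C(O[Si](C)(OCC)OCC)c2c(OCc3ccccc3)cccc2O1 | intermediate
6 | (S)-5-(benzyloxy)-2-methylchroman-4-one | C[C@H]1CC(=O)c2c(OCc3ccccc3)cccc2O1 | intermediate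
7 | (S)-5-(benzyloxy)-2-methyl-2H-chromen-4-yl trifluoromethanesulfonate | C[C@H]1C=C(OS(=O)(=O)C(F)(F)F)c2c(OCc3ccccc3)cccc2O1 | intermediate
8 | methyl (S)-5-(benzyloxy)-2-methyl-2H-chromene-4-carboxylate | C[C@H]1C=C(C(=O)OC)c2c(OCc3ccccc3)cccc2O1 | intermediate
9 | methyl (2S,4R)-5-(benzyloxy)-2-methylchroman-4-carboxylate (cis) | C[C@H]1C[C@@H](C(=O)OC)c2c(OCc3ccccc3)cccc2O1 | intermediate
10 | (2S,4R)-5-(benzyloxy)-2-methylchroman-4-carbaldehyde (cis) | C[C@H]1C[C@@H](C=O)c2c(OCc3ccccc3)cccc2O1 | intermediate
11 | N,N-diethyl-2-methoxybenzamide | CCN(CC)C(=O)c1ccccc1OC | starting material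
12 | [2-(diethylcarbamoyl)-3-methoxyphenyl]lithium | [Li]c1cccc(OC)c1C(=O)N(CC)CC | intermediate
13 | 2-{[(2S,4R)-5-(benzyloxy)-2-methylchroman-4-yl](hydroxy)methyl}-N,N-diethyl-6-methoxybenzamide (both carbinol epimers) | CCN(CC)C(=O)c1c(OC)cccc1C(O)[C@@H]1C[C@H](C)Oc2cccc(OCc3ccccc3)c21 | intermediate
14 | 3-[(2S,4R)-5-(benzyloxy)-2-methylchroman-4-yl]-7-methoxy-2-benzofuran-1(3H)-one (both epimers at the lactone carbon) | COc1cccc2c1C(=O)OC2[C@@H]1C[C@H](C)Oc2cccc(OCc3ccccc3)c21 | intermediate
15 | methyl acrylate | C=CC(=O)OC | starting material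
16 | 3-lithio derivative of phthalide 14 | COc1cccc2c1C(=O)OC2([Li])[C@@H]1C[C@H](C)Oc2cccc(OCc3ccccc3)c21 | intermediate
17 | methyl 4-[(2S,4R)-5-(benzyloxy)-2-methylchroman-4-yl]-4-hydroxy-8-methoxy-1-oxo-1,2,3,4-tetrahydronaphthalene-2-carboxylate (diastereomer mixture) | COC(=O)C1CC(O)([C@@H]2C[C@H](C)Oc3cccc(OCc4ccccc4)c32)c2cccc(OC)c2C1=O | intermediate
18 | methyl 4-[(2S,4S)-5-(benzyloxy)-2-methylchroman-4-yl]-1-hydroxy-8-methoxy-2-naphthoate | COC(=O)c1cc([C@@H]2C[C@H](C)Oc3cccc(OCc4ccccc4)c32)c2cccc(OC)c2c1O | intermediate
19 | 4-[(2S,4S)-5-(benzyloxy)-2-methylchroman-4-yl]-1-hydroxy-8-methoxy-2-naphthoic acid | OC(=O)c1cc([C@@H]2C[C@H](C)Oc3cccc(OCc4ccccc4)c32)c2cccc(OC)c2c1O | intermediate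
20 | 4-[(2S,4S)-5-(benzyloxy)-2-methylchroman-4-yl]-8-methoxynaphthalen-1-ol | COc1cccc2c([C@@H]3C[C@H](C)Oc4cccc(OCc5ccccc5)c43)ccc(O)c12 | intermediate
21 | (2S,4S)-5-(benzyloxy)-4-(4,5-dimethoxynaphthalen-1-yl)-2-methylchroman | COc1cccc2c([C@@H]3C[C@H](C)Oc4cccc(OCc5ccccc5)c43)ccc(OC)c12 | intermediate
22 | (2S,4S)-4-(4,5-dimethoxynaphthalen-1-yl)-2-methylchroman-5-ol (cladonaphchrom B) | COc1cccc2c([C@@H]3C[C@H](C)Oc4cccc(O)c43)ccc(OC)c12 | target

**Step count and risks**

Total step count: 13. Longest linear sequence: 13 steps (1 to 22); the other two starting materials, 11 and 15, are commercial and enter at steps 8 and 9.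

Steps most likely to fail:

Step 9. The anion of 14 is tertiary and flanked by the bulky chroman, so conjugate addition may be slow enough that anionic polymerisation of the acrylate or retro-Michael reaction takes over. During the acid dehydration, a hydride shift from chroman C4 to the benzylic cation could also scramble the C4 configuration. The fallback sets out from triflate 7 and joins the aryl group by cross-coupling instead of building it. Commercial 1,8-dimethoxynaphthalene is brominated para to one methoxy group with NBS in MeCN to give 4-bromo-1,8-dimethoxynaphthalene F1. Bromine–lithium exchange with n-BuLi at −78 °C, quenching with B(Oi-Pr)3 and acidic work-up give (4,5-dimethoxynaphthalen-1-yl)boronic acid F2. Suzuki–Miyaura coupling of F2 with 7 (Pd(OAc)2, SPhos, K3PO4, toluene/H2O) gives (S)-5-(benzyloxy)-4-(4,5-dimethoxynaphthalen-1-yl)-2-methyl-2H-chromene F3. Hydrogenation of F3 over Pd/C poisoned with 2,2'-bipyridyl, anti to the C2 methyl group, returns to the route at 21.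

Step 8. The hindered, basic aryllithium may enolise the α-aryl aldehyde instead of adding to it, which would erode the cis configuration at C4 or return epimerised aldehyde. The fallback sets out from unsaturated ester 8 and postpones the alkene reduction until after the carbon–carbon bond is made, so that no epimerisable aldehyde is handled. Reduction of 8 with i-Bu2AlH (2.2 equiv, −78 °C) gives [(S)-5-(benzyloxy)-2-methyl-2H-chromen-4-yl]methanol F4, and MnO2 in CH2Cl2 oxidises it to (S)-5-(benzyloxy)-2-methyl-2H-chromene-4-carbaldehyde F5, which has no α-stereocentre. Addition of aryllithium 12 to F5 gives 2-{[(S)-5-(benzyloxy)-2-methyl-2H-chromen-4-yl](hydroxy)methyl}-N,N-diethyl-6-methoxybenzamide F6, and catalytic TsOH in toluene lactonises it to 3-[(S)-5-(benzyloxy)-2-methyl-2H-chromen-4-yl]-7-methoxy-2-benzofuran-1(3H)-one F7. Homogeneous hydrogenation of F7 with [Ir(cod)(PCy3)(py)]PF6 in CH2Cl2, again anti to the C2 methyl group and without risk to the benzyl ether or the allylic lactone C–O bond, returns to the route at 14.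

Step 6. The C2 methyl group is small and two atoms away from C4, so facial discrimination on the catalyst surface may be incomplete, and the poisoned catalyst may still cleave some benzyl ether. The fallback sets out from 8 and replaces substrate control by catalyst control. Saponification of 8 (LiOH, THF/H2O) gives (S)-5-(benzyloxy)-2-methyl-2H-chromene-4-carboxylic acid F8. Carboxylate-directed asymmetric hydrogenation with Ru(OAc)2(BINAP), in the ligand antipode matched to the bias of the C2 methyl group, gives (2S,4R)-5-(benzyloxy)-2-methylchroman-4-carboxylic acid F9. Esterification of F9 with TMSCHN2 in toluene/MeOH, which needs no base, returns to the route at 9.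

**Further compounds**

F1 | step 9 | 4-bromo-1,8-dimethoxynaphthalene | COc1cccc2c(Br)ccc(OC)c12
F2 | step 9 | (4,5-dimethoxynaphthalen-1-yl)boronic acid | COc1cccc2c(B(O)O)ccc(OC)c12
F3 | step 9 | (S)-5-(benzyloxy)-4-(4,5-dimethoxynaphthalen-1-yl)-2-methyl-2H-chromene | C[C@H]1C=C(c2ccc(OC)c3c(OC)cccc23)c2c(OCc3ccccc3)cccc2O1
F4 | step 8 | [(S)-5-(benzyloxy)-2-methyl-2H-chromen-4-yl]methanol | C[C@H]1C=C(CO)c2c(OCc3ccccc3)cccc2O1
F5 | step 8 | (S)-5-(benzyloxy)-2-methyl-2H-chromene-4-carbaldehyde | C[C@H]1C=C(C=O)c2c(OCc3ccccc3)cccc2O1
F6 | step 8 | 2-{[(S)-5-(benzyloxy)-2-methyl-2H-chromen-4-yl](hydroxy)methyl}-N,N-diethyl-6-methoxybenzamide | CCN(CC)C(=O)c1c(OC)cccc1C(O)C1=C[C@H](C)Oc2cccc(OCc3ccccc3)c21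
F7 | step 8 | 3-[(S)-5-(benzyloxy)-2-methyl-2H-chromen-4-yl]-7-methoxy-2-benzofuran-1(3H)-one | COc1cccc2c1C(=O)OC2C1=C[C@H](C)Oc2cccc(OCc3ccccc3)c21
F8 | step 6 | (S)-5-(benzyloxy)-2-methyl-2H-chromene-4-carboxylic acid | C[C@H]1C=C(C(=O)O)c2c(OCc3ccccc3)cccc2O1
F9 | step 6 | (2S,4R)-5-(benzyloxy)-2-methylchroman-4-carboxylic acid | C[C@H]1C[C@@H](C(=O)O)c2c(OCc3ccccc3)cccc2O1
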